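**Strategy.** The route rests on an aldol-type disconnection of the C1–C5 bond, made possible by a temporary ketone at C10 (ring A = cyclopentane C1–C5, ring B = cyclohexene C5–C10). In one operation, reduction of bromo ketone aldehyde 11 gives a ring B dienolate that attacks the aldehyde through C5: ring A closes, the quaternary spiro carbon C5 and the carbinol carbon C1 are set, and C6=C7 is left in place. The step exploits the 1,3-relation between the C1 oxygen and C10 across C5 and the allylic position of C5 next to C6=C7. The precursor is a 2-alkyl-3-methylcyclohexenone whose side chain, including the isopropenyl-bearing C3, comes from (S)-limonene; C10 and C9 are functionalised afterwards.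

Key step: step 5

Remark: C1–C10 are the spiro[4.5]decane locants used above (C3 carries the isopropenyl group); 1 and 5 are taken as commercial, and 14–16 are carried as C10 epimer mixtures that converge in step 9.

Step 1
Reactants: 1 (S)-limonene
Product: 4 (5S)-7,7-dimethoxy-5-(prop-1-en-2-yl)heptan-2-one, via hydroperoxy aldehyde 2 (not isolated), via hydroperoxy acetal 3 (not isolated)
Conditions: O3 (1 equiv), CH2Cl2/MeOH, −78 °C; TsOH (cat.), 20 °C; NaHCO3, then Me2S
Reagents that add atoms: ozone [O-][O+]=O; methanol CO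
Why: Ozonolysis should occur at the more electron-rich trisubstituted ring alkene, and methanol trapping of the carbonyl oxide followed by acid acetalisation of the aldehyde and reduction of the hydroperoxide differentiates the two termini; the C3 stereocentre is taken unchanged from the chiral pool.

Step 2
Reactants: 4 (5S)-7,7-dimethoxy-5-(prop-1-en-2-yl)heptan-2-one, 5 3-(trimethylsilyl)but-3-en-2-one
Product: 8 2-[(2S)-4,4-dimethoxy-2-(prop-1-en-2-yl)butyl]-3-methylcyclohex-2-en-1-one, via silyl diketone 6 (not isolated), via diketone 7 (not isolated)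
Conditions: LiN(i-Pr)2, THF, −78 °C; 5, −78 to 0 °C; then KOH, MeOH, 65 °C
Reagents that add atoms: none
Why: This is a Robinson annulation with an α-silyl vinyl ketone: the kinetic enolate at the methyl group (C9) adds to the enone, and after desilylation the 2,6-diketone should close by aldol condensation of the internal methylene C5 onto the unhindered methyl ketone, giving the more substituted enone.

Step 3
Reactants: 8 2-[(2S)-4,4-dimethoxy-2-(prop-1-en-2-yl)butyl]-3-methylcyclohex-2-en-1-one
Product: 10 2-bromo-2-[(2R)-4,4-dimethoxy-2-(prop-1-en-2-yl)butyl]-3-methylcyclohex-3-en-1-one, via potassium dienolate 9 (not isolated)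
Conditions: KN(SiMe3)2 (0.95 equiv), THF, −78 to 0 °C; then N-bromosuccinimide, −78 °C
Reagents that add atoms: N-bromosuccinimide O=C1CCC(=O)N1Br
Why: Equilibration gives the extended (thermodynamic) dienolate, which takes electrophilic bromine at the α-carbon C5 with deconjugation (deconjugative α-halogenation); the new centre is erased in step 5, and the allylic C7 bromide would give the same dienolate there.

Step 4
Reactants: 10 2-bromo-2-[(2R)-4,4-dimethoxy-2-(prop-1-en-2-yl)butyl]-3-methylcyclohex-3-en-1-one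
Product: 11 (3R)-4-(1-bromo-2-methyl-6-oxocyclohex-2-en-1-yl)-3-(prop-1-en-2-yl)butanal
Conditions: LiBF4, MeCN/H2O (98:2), 20 °C
Reagents that add atoms: water O
Why: Lewis-acid-promoted acetal hydrolysis under nearly neutral conditions should free the aldehyde without disturbing the tertiary bromide or the isopropenyl group.

Step 5
Reactants: 11 (3R)-4-(1-bromo-2-methyl-6-oxocyclohex-2-en-1-yl)-3-(prop-1-en-2-yl)butanal
Product: 13 (1R,3S,5R)-1-hydroxy-6-methyl-3-(prop-1-en-2-yl)spiro[4.5]dec-6-en-10-one, via samarium dienolate 12 (not isolated)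
Conditions: SmI2 (2.2 equiv), THF, −78 °C, slow addition of 11; then aqueous NH4Cl
Reagents that add atoms: none
Why: SmI2 reduces the C–Br bond to the samarium dienolate 12, whose α-carbon C5 adds to the tethered aldehyde; the closest known reaction is the samarium-mediated intramolecular Reformatsky-type aldol of α-bromo ketones, here run on a vinylogous enolate. Ring A closes in a 5-(enolexo)-exo-trig mode, the alternative attack through C7 requiring a bridged seven-membered ring. C5 and C1 are formed together in a closed six-membered transition state in which trivalent samarium bridges the enolate oxygen on C10 and the aldehyde oxygen, so the C1–O bond ends syn to C10. The C3 isopropenyl group should sit pseudo-equatorial on the convex face of this bicyclic array, anti to the metal-bound oxygen, which sets C1 and C5 relative to C3 (1R,5R with 3S). The step needs reduction of the bromo ketone before the aldehyde, secured by the much faster C–Br reduction at −78 °C, and α- over γ-attack, secured by ring size. The aldol cannot dehydrate because C5 is quaternary, and C6=C7 cannot move into conjugation.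

Step 6
Reactants: 13 (1R,3S,5R)-1-hydroxy-6-methyl-3-(prop-1-en-2-yl)spiro[4.5]dec-6-en-10-one
Product: 14 (1R,3S,5R)-6,10-dimethyl-3-(prop-1-en-2-yl)spiro[4.5]dec-6-ene-1,10-diol (C10 epimers)
Conditions: MeLi (3 equiv), CeCl3 (3 equiv), THF, −78 °C
Reagents that add atoms: methyllithium [Li]C
Why: Organocerium addition should reach the hindered, enolisable C10 ketone without retro-aldol of the cold aldolate; the configuration created at C10 is irrelevant because step 9 passes through a planar radical.

Step 7
Reactants: 14 (1R,3S,5R)-6,10-dimethyl-3-(prop-1-en-2-yl)spiro[4.5]dec-6-ene-1,10-diol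
Product: 15 (1R,3S,5R)-10-hydroxy-6,10-dimethyl-3-(prop-1-en-2-yl)spiro[4.5]dec-6-en-1-yl 2-methylpropanoate
Conditions: isobutyric anhydride, DMAP (cat.), Et3N, CH2Cl2, 20 °C
Reagents that add atoms: isobutyric anhydride CC(C)C(=O)OC(=O)C(C)C
Why: DMAP-catalysed acylation should take the secondary C1 hydroxyl and leave the tertiary C10 hydroxyl, installing the final ester, which later shields one face of C10.

Step 8
Reactants: 15 (1R,3S,5R)-10-hydroxy-6,10-dimethyl-3-(prop-1-en-2-yl)spiro[4.5]dec-6-en-1-yl 2-methylpropanoate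
Product: 16 methyl (1R,3S,5R)-6,10-dimethyl-1-(2-methylpropanoyloxy)-3-(prop-1-en-2-yl)spiro[4.5]dec-6-en-10-yl oxalate
Conditions: methyl chlorooxoacetate, DMAP, pyridine, CH2Cl2, 0 to 40 °C
Reagents that add atoms: methyl chlorooxoacetate COC(=O)C(=O)Cl
Why: The very electrophilic oxalyl half-ester chloride should acylate even this hindered tertiary alcohol and provide the precursor for radical deoxygenation.

Step 9
Reactants: 16 methyl (1R,3S,5R)-6,10-dimethyl-1-(2-methylpropanoyloxy)-3-(prop-1-en-2-yl)spiro[4.5]dec-6-en-10-yl oxalate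
Product: 17 (1R,3S,5R,10R)-6,10-dimethyl-3-(prop-1-en-2-yl)spiro[4.5]dec-6-en-1-yl 2-methylpropanoate
Conditions: Bu3SnH (5 equiv, about 1 M), AIBN (cat.), toluene, 110 °C
Reagents that add atoms: none
Why: In this Barton–McCombie-type deoxygenation of a tertiary oxalate the planar C10 radical should take hydrogen from the ring B face that carries C4H2, anti to the isobutyrate on C1 that overhangs C10, so the methyl group ends cis to C1; the high stannane concentration suppresses homoallyl rearrangement.

Step 10
Reactants: 17 (1R,3S,5R,10R)-6,10-dimethyl-3-(prop-1-en-2-yl)spiro[4.5]dec-6-en-1-yl 2-methylpropanoate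
Product: 18 (1R,3S,5R,10R)-6,10-dimethyl-8-oxo-3-(prop-1-en-2-yl)spiro[4.5]dec-6-en-1-yl 2-methylpropanoate
Conditions: CrO3, 3,5-dimethylpyrazole, CH2Cl2, −20 °C
Reagents that add atoms: chromium trioxide O=[Cr](=O)=O
Why: Allylic oxidation should occur at C8, the only ring methylene allylic to C6=C7, as in related sesquiterpene oxidations that leave an isopropenyl group intact.

Step 11
Reactants: 18 (1R,3S,5R,10R)-6,10-dimethyl-8-oxo-3-(prop-1-en-2-yl)spiro[4.5]dec-6-en-1-yl 2-methylpropanoate
Product: 19 (1R,3S,5R,9R,10S)-9-acetoxy-6,10-dimethyl-8-oxo-3-(prop-1-en-2-yl)spiro[4.5]dec-6-en-1-yl 2-methylpropanoate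
Conditions: Mn(OAc)3·2H2O (2.5 equiv), benzene, 80 °C
Reagents that add atoms: manganese triacetate CC(=O)[O-].CC(=O)[O-].CC(=O)[O-].[Mn+3]
Why: Mn(OAc)3 α′-acetoxylation of the enone should deliver acetate to C9 anti to the neighbouring C10 methyl group, and this ketone-adjacent centre can also equilibrate to the trans arrangement (9R).

**Compound list**

1 | (S)-limonene, (4S)-1-methyl-4-(prop-1-en-2-yl)cyclohex-1-ene | CC1=CC[C@H](CC1)C(C)=C | starting material
2 | (3S)-6-hydroperoxy-6-methoxy-3-(prop-1-en-2-yl)heptanal (C6 epimers) | O=CC[C@H](CCC(C)(OC)OO)C(C)=C | intermediate (not isolated)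
3 | (5S)-2-hydroperoxy-2,7,7-trimethoxy-5-(prop-1-en-2-yl)heptane (C2 epimers) | COC(OC)C[C@H](CCC(C)(OC)OO)C(C)=C | intermediate (not isolated)
4 | (5S)-7,7-dimethoxy-5-(prop-1-en-2-yl)heptan-2-one | COC(OC)C[C@H](CCC(C)=O)C(C)=C | intermediate
5 | 3-(trimethylsilyl)but-3-en-2-one | CC(=O)C(=C)[Si](C)(C)C | starting material
6 | (9S)-11,11-dimethoxy-9-(prop-1-en-2-yl)-3-(trimethylsilyl)undecane-2,6-dione (C3 epimers) | COC(OC)C[C@H](CCC(=O)CCC(C(C)=O)[Si](C)(C)C)C(C)=C | intermediate (not isolated)
7 | (9S)-11,11-dimethoxy-9-(prop-1-en-2-yl)undecane-2,6-dione | COC(OC)C[C@H](CCC(=O)CCCC(C)=O)C(C)=C | intermediate (not isolated)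
8 | 2-[(2S)-4,4-dimethoxy-2-(prop-1-en-2-yl)butyl]-3-methylcyclohex-2-en-1-one | COC(OC)C[C@H](CC1=C(C)CCCC1=O)C(C)=C | intermediate
9 | potassium 2-[(2S)-4,4-dimethoxy-2-(prop-1-en-2-yl)butyl]-3-methylcyclohexa-1,3-dien-1-olate | COC(OC)C[C@H](CC1=C([O-])CCC=C1C)C(C)=C.[K+] | intermediate (not isolated)
10 | 2-bromo-2-[(2R)-4,4-dimethoxy-2-(prop-1-en-2-yl)butyl]-3-methylcyclohex-3-en-1-one (ring C2 epimers) | COC(OC)C[C@H](CC1(Br)C(C)=CCCC1=O)C(C)=C | intermediate
11 | (3R)-4-(1-bromo-2-methyl-6-oxocyclohex-2-en-1-yl)-3-(prop-1-en-2-yl)butanal (ring C1 epimers) | O=CC[C@H](CC1(Br)C(C)=CCCC1=O)C(C)=C | intermediate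
12 | (3S)-4-[2-(diiodosamariooxy)-6-methylcyclohexa-1,5-dien-1-yl]-3-(prop-1-en-2-yl)butanal | O=CC[C@H](CC1=C(O[Sm](I)I)CCC=C1C)C(C)=C | intermediate (not isolated)
13 | (1R,3S,5R)-1-hydroxy-6-methyl-3-(prop-1-en-2-yl)spiro[4.5]dec-6-en-10-one | C=C(C)[C@@H]1C[C@@H](O)[C@@]2(C1)C(C)=CCCC2=O | intermediate
14 | (1R,3S,5R)-6,10-dimethyl-3-(prop-1-en-2-yl)spiro[4.5]dec-6-ene-1,10-diol (C10 epimers) | C=C(C)[C@@H]1C[C@@H](O)[C@@]2(C1)C(C)=CCCC2(C)O | intermediate
15 | (1R,3S,5R)-10-hydroxy-6,10-dimethyl-3-(prop-1-en-2-yl)spiro[4.5]dec-6-en-1-yl 2-methylpropanoate (C10 epimers) | C=C(C)[C@@H]1C[C@@H](OC(=O)C(C)C)[C@@]2(C1)C(C)=CCCC2(C)O | intermediate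
16 | methyl (1R,3S,5R)-6,10-dimethyl-1-(2-methylpropanoyloxy)-3-(prop-1-en-2-yl)spiro[4.5]dec-6-en-10-yl oxalate (C10 epimers) | C=C(C)[C@@H]1C[C@@H](OC(=O)C(C)C)[C@@]2(C1)C(C)=CCCC2(C)OC(=O)C(=O)OC | intermediate
17 | (1R,3S,5R,10R)-6,10-dimethyl-3-(prop-1-en-2-yl)spiro[4.5]dec-6-en-1-yl 2-methylpropanoate | C=C(C)[C@@H]1C[C@@H](OC(=O)C(C)C)[C@@]2(C1)C(C)=CCC[C@H]2C | intermediate
18 | (1R,3S,5R,10R)-6,10-dimethyl-8-oxo-3-(prop-1-en-2-yl)spiro[4.5]dec-6-en-1-yl 2-methylpropanoate | C=C(C)[C@@H]1C[C@@H](OC(=O)C(C)C)[C@@]2(C1)C(C)=CC(=O)C[C@H]2C | intermediate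
19 | (1R,3S,5R,9R,10S)-9-acetoxy-6,10-dimethyl-8-oxo-3-(prop-1-en-2-yl)spiro[4.5]dec-6-en-1-yl 2-methylpropanoate | C=C(C)[C@@H]1C[C@@H](OC(=O)C(C)C)[C@@]2(C1)C(C)=CC(=O)[C@H](OC(C)=O)[C@H]2C | target

**Totals.** Total step count: 11. Longest linear sequence: 11 steps (from 1).

**Steps most likely to fail**

Step 5. The remote C3 substituent may discriminate poorly between the two faces of the dienolate, and the aldehyde may be reduced or pinacol-coupled by divalent samarium before the enolate forms. The fallback sets out from 11 and replaces electron transfer by a radical chain: Ph3SnH and Et3B (trace of air) in benzene at 20 °C would abstract bromine and convert the α-keto allyl radical into the diethylboron dienolate F1. F1 should close ring A through a compact boron-centred Zimmerman–Traxler transition state in a neutral, non-reducing medium; buffered H2O2 work-up returns to the route at 13.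

Step 9. Hydrogen may be delivered to the planar C10 radical from the wrong face, or the tertiary oxalate may eliminate. The fallback sets out from 13 and delivers the methyl carbon from the C1 oxygen instead.
- TsNHNH2 in MeOH would give the tosylhydrazone F2.
- A Shapiro reaction (n-BuLi, 4 equiv, THF, −78 to 20 °C, then water) would give the homoallylic dienol F3, with C9=C10 formed regiospecifically because C5 is quaternary.
- (Bromomethyl)chlorodimethylsilane with Et3N and DMAP would give the bromomethylsilyl ether F4.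
- Bu3SnH and AIBN in benzene at 80 °C would cyclise F4 6-exo onto C10, which can only be reached on the face of C1, to give the cyclic siloxane F5.
- Protodesilylation with Bu4NF in DMF at 75 °C would give the C10-methyl alcohol F6.
- Acylation with isobutyric anhydride and DMAP comes back to the route at 17.

Step 2. The Michael step may over-add, or the diketone may close in the alternative aldol mode (methyl group onto the C10 ketone). The fallback sets out from 4: the same kinetic enolate would be alkylated with (Z)-1-bromo-3-iodobut-2-ene to give the vinyl iodide ketone F7. Intramolecular α-alkenylation of the ketone (Pd(PPh3)4, KOt-Bu, THF, 65 °C, zerovalent palladium) can only form the six-membered ring through C5 and would give the β,γ-unsaturated ketone F8. DBU moves the double bond into conjugation and comes back to the route at 8.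

**Further compounds**

F1 | step 5 | (3S)-4-[2-(diethylboryloxy)-6-methylcyclohexa-1,5-dien-1-yl]-3-(prop-1-en-2-yl)butanal | O=CC[C@H](CC1=C(OB(CC)CC)CCC=C1C)C(C)=C
F2 | step 9 | 4-methylbenzenesulfonylhydrazone of 13 at C10 (stereocentres as in 13) | C=C(C)[C@@H]1C[C@@H](O)[C@@]2(C1)C(C)=CCCC2=NNS(=O)(=O)c3ccc(C)cc3
F3 | step 9 | (1R,3S,5R)-6-methyl-3-(prop-1-en-2-yl)spiro[4.5]deca-6,9-dien-1-ol | C=C(C)[C@@H]1C[C@@H](O)[C@@]2(C1)C(C)=CCC=C2
F4 | step 9 | (bromomethyl)dimethylsilyl ether of F3 at the C1 oxygen | C=C(C)[C@@H]1C[C@@H](O[Si](C)(C)CBr)[C@@]2(C1)C(C)=CCC=C2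
F5 | step 9 | cyclic siloxane in which O–SiMe2–CH2 bridges C1 and C10 (CH2 on C10 cis to C1), C6=C7 retained | C=C(C)[C@@H]1C[C@@H](O[Si]3(C)C)[C@@]2(C1)C(C)=CCC[C@H]2C3
F6 | step 9 | (1R,3S,5R,10R)-6,10-dimethyl-3-(prop-1-en-2-yl)spiro[4.5]dec-6-en-1-ol | C=C(C)[C@@H]1C[C@@H](O)[C@@]2(C1)C(C)=CCC[C@H]2C
F7 | step 2 | (3S,9Z)-10-iodo-1,1-dimethoxy-3-(prop-1-en-2-yl)undec-9-en-6-one | COC(OC)C[C@H](CCC(=O)CC/C=C(/C)I)C(C)=C
F8 | step 2 | 2-[(2S)-4,4-dimethoxy-2-(prop-1-en-2-yl)butyl]-3-methylcyclohex-3-en-1-one (ring C2 epimers) | COC(OC)C[C@H](CC1C(C)=CCCC1=O)C(C)=C
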